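**Plan**

1. Numbering: ring A is the formyl-bearing ring, numbered as a benzoic acid (A-1 carries the lactone carbonyl, A-2 the ether oxygen, A-3 CHO, A-4 OH, A-6 CH3). Ring B uses chromanone numbering (O-6 is the ether oxygen, O-7 the ester oxygen).
2. Retrosynthetic cuts, in order: the A-4 O–CH3 protecting group; the lactone C(=O)–O-7 bond; the formyl carbon is re-tied to O-7 as a benzyl ether; the O-6–A-2 and A-1–CO2 bonds are then cut together (aryne A-1≡A-2, tethered phenoxide, CO2); then the benzyl ether C–O bond; then the pyranone of ring B.
3. Enabling feature: A-2 (ether) and A-1 (carboxyl) are neighbouring ring carbons, the two ends of an aryne, and A-2 is flanked by the formyl carbon A-3, which can reach O-7 of the catechol unit of ring B. A temporary seven-membered 11H-dibenzo[b,e][1,4]dioxepine ring therefore delivers O-6 to A-2 only and forces CO2 onto A-1.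
4. Forward order: the ring A aryne precursor (steps 1–4) and the chromanone of ring B (steps 5–6) are made separately and joined (step 7). Step 8 closes the temporary dioxepine ring and installs CO2H, step 9 opens it to CHO and 7-OH, step 10 closes the depsidone ring, and step 11 frees the phenol.
5. Stereochemistry: the target has no stereocentre, so none has to be set; the hemiacetal carbon in step 9 is transient.

Key step: step 8

Assumption: compounds 1, 9 and 12 are taken to be commercial; no other assumption about the chemistry is needed.

**Route**

Step 1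
Reactants: 1 2,6-dimethoxy-4-methylbenzaldehyde
Product: 2 3-bromo-2,6-dimethoxy-4-methylbenzaldehyde
Conditions: NBS (1.0 equiv), MeCN, 0 °C to rt
Reagents that add atoms: N-bromosuccinimide O=C1CCC(=O)N1Br
Why: Electrophilic aromatic bromination; the two free positions of the symmetric ring are equivalent and each is ortho and para to a methoxy group, so one equivalent of NBS should give a single monobromide.

Step 2
Reactants: 2 3-bromo-2,6-dimethoxy-4-methylbenzaldehyde
Product: 3 3-bromo-2-hydroxy-6-methoxy-4-methylbenzaldehyde
Conditions: BCl3 (1.1 equiv), CH2Cl2, −78 to 0 °C; aqueous work-up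
Reagents that add atoms: none
Why: Lewis acid ether cleavage assisted by chelation to the formyl oxygen; of the two ortho methoxy groups the one wedged between CHO and Br is twisted out of the ring plane, more basic and relieved of strain on cleavage, so it should be cleaved first and leave bromine ortho to the new phenol.

Step 3
Reactants: 3 3-bromo-2-hydroxy-6-methoxy-4-methylbenzaldehyde
Product: 4 6-bromo-2-(hydroxymethyl)-3-methoxy-5-methylphenol
Conditions: NaBH4, MeOH, 0 °C
Reagents that add atoms: none
Why: Hydride reduction of the aldehyde to the salicyl alcohol; the aryl bromide and the phenol are inert to NaBH4.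

Step 4
Reactants: 4 6-bromo-2-(hydroxymethyl)-3-methoxy-5-methylphenol
Product: 8 2-(hydroxymethyl)-3-methoxy-5-methyl-6-(trimethylsilyl)phenyl trifluoromethanesulfonate, via bis(trimethylsilyl) ether 5 (not isolated), via lithium phenoxide 6 (not isolated), via silyl ether triflate 7 (not isolated)
Conditions: HMDS, THF, 70 °C, then evaporation; n-BuLi (1.05 equiv), THF, −78 °C; Tf2O, −78 °C to rt; 1 M HCl/THF work-up
Reagents that add atoms: hexamethyldisilazane C[Si](C)(C)N[Si](C)(C)C; trifluoromethanesulfonic anhydride O=S(=O)(OS(=O)(=O)C(F)(F)F)C(F)(F)F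
Why: Standard preparation of ortho-silylaryl triflates: after O-silylation, bromine–lithium exchange triggers a 1,3 O-to-C silyl shift (retro-Brook rearrangement) that places SiMe3 on the carbon that carried bromine and frees only the neighbouring phenoxide, which is triflated, while the primary silyl ether falls off on acidic work-up.

Step 5
Reactants: 9 2,4-dihydroxy-6-methylbenzaldehyde
Product: 11 6-methylbenzene-1,2,4-triol, via aryl formate 10 (not isolated)
Conditions: 30% H2O2 (1.1 equiv), 1 M NaOH, 0 °C to rt, N2; then HCl to pH 3; used crude under N2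
Reagents that add atoms: hydrogen peroxide OO
Why: Dakin oxidation: hydroperoxide adds to the aldehyde, the electron-rich aryl group (ortho and para hydroxyls) migrates to oxygen and the formate is saponified, which puts the third oxygen exactly on the carbon that carried CHO.

Step 6
Reactants: 11 6-methylbenzene-1,2,4-triol; 12 3-methylbut-2-enoic acid
Product: 14 6,7-dihydroxy-2,2,5-trimethylchroman-4-one, via aryl enone 13 (not isolated)
Conditions: BF3·OEt2 (solvent), 80 °C, N2; aqueous work-up
Reagents that add atoms: none
Why: Friedel–Crafts acylation followed by oxa-Michael ring closure (one-flask chromanone synthesis from a phenol and an unsaturated acid); acylation is expected at C-5 of the triol, para to the 2-OH and ortho to the 4-OH, and not at C-3 squeezed between two hydroxyls, and only the 4-OH can then close the pyranone.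

Step 7
Reactants: 8 2-(hydroxymethyl)-3-methoxy-5-methyl-6-(trimethylsilyl)phenyl trifluoromethanesulfonate; 14 6,7-dihydroxy-2,2,5-trimethylchroman-4-one
Product: 15 2-{[(6-hydroxy-2,2,5-trimethyl-4-oxochroman-7-yl)oxy]methyl}-3-methoxy-5-methyl-6-(trimethylsilyl)phenyl trifluoromethanesulfonate
Conditions: PPh3, DIAD, THF, 0 °C to rt
Reagents that add atoms: none
Why: Mitsunobu etherification of a primary benzylic alcohol; the 7-OH, para to the chromanone carbonyl, is the more acidic and less hindered phenol and should act as the pronucleophile, leaving the flanked 6-OH free.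

Step 8
Reactants: 15 2-{[(6-hydroxy-2,2,5-trimethyl-4-oxochroman-7-yl)oxy]methyl}-3-methoxy-5-methyl-6-(trimethylsilyl)phenyl trifluoromethanesulfonate
Product: 18 dibenzodioxepine acid, via potassium phenoxide 16 (not isolated), via aryne 17 (not isolated)
Conditions: KH (1.0 equiv), THF, 0 °C; then KF, 18-crown-6, CO2 (1 atm), THF (0.005 M), 0 °C to rt; 1 M HCl
Reagents that add atoms: carbon dioxide O=C=O
Why: Proposed new method: fluoride attacks the SiMe3 group on A-1 and expels the triflate on A-2 to give aryne 17; the phenoxide oxygen O-6, held next to A-2 by the A-3 CH2–O-7 tether, adds to A-2, and the aryl anion left on A-1 is trapped by CO2 as the carboxylate. The closest known reaction types are the fluoride-triggered three-component coupling of arynes, amines and CO2 to anthranilic acids and the cyclization of tethered oxygen or nitrogen nucleophiles onto arynes; what is new is a tethered phenoxide as the nucleophile of the CO2 coupling. One ring closes, the seven-membered dioxepine, by attack on the aryne carbon that carries the tether, so that the aryne bond stays outside the new ring (exo mode); attack on A-1 would need an eight-membered ring bridging meta positions and is geometrically excluded. No stereocentre is formed. The step needs regiocontrol on both rings and capture of the aryl anion by CO2 and not by a proton: O-7 is blocked as the tether so only O-6 can add, the tether decides which aryne carbon takes oxygen, and the preformed potassium phenoxide in dry THF at high dilution under CO2 leaves no proton source and little chance for intermolecular addition.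

Step 9
Reactants: 18 dibenzodioxepine acid
Product: 20 3-formyl-2-[(7-hydroxy-2,2,5-trimethyl-4-oxochroman-6-yl)oxy]-4-methoxy-6-methylbenzoic acid, via cyclic hemiacetal 19 (not isolated)
Conditions: DDQ (1.5 equiv), CH2Cl2/pH 7 buffer, rt
Reagents that add atoms: water O
Why: Oxidative cleavage of an electron-rich benzyl aryl ether with DDQ, as for alkoxybenzyl protecting groups: hydride abstraction from the ring methylene gives an oxocarbenium ion stabilized by the two ortho oxygens of ring A, water adds and hemiacetal 19 opens, so the tether carbon becomes the formyl group and the 7-OH is freed.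

Step 10
Reactants: 20 3-formyl-2-[(7-hydroxy-2,2,5-trimethyl-4-oxochroman-6-yl)oxy]-4-methoxy-6-methylbenzoic acid
Product: 22 O-methylmollicellin A, via mixed anhydride 21 (not isolated)
Conditions: (CF3CO)2O, toluene (0.01 M), 0 °C to rt; aqueous NaHCO3 work-up
Reagents that add atoms: none
Why: Lactonization through the mixed trifluoroacetic anhydride, a standard way to esterify di-ortho-substituted benzoic acids with phenols because the acylium-like activation sidesteps the steric hindrance; the seven-membered depsidone ring closes by attack of the 7-OH on the activated carboxyl.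

Step 11
Reactants: 22 O-methylmollicellin A
Product: 23 mollicellin A
Conditions: BCl3 (3 equiv), CH2Cl2, −78 to 0 °C; aqueous work-up
Reagents that add atoms: none
Why: Chelation-controlled cleavage of the methyl ether ortho to the formyl group by BCl3, which at low temperature should spare the diaryl ether, the aryl lactone and the chromanone ether.

**Compound list**

1 | 2,6-dimethoxy-4-methylbenzaldehyde | COc1cc(C)cc(OC)c1C=O | starting material
2 | 3-bromo-2,6-dimethoxy-4-methylbenzaldehyde | COc1cc(C)c(Br)c(OC)c1C=O | intermediate
3 | 3-bromo-2-hydroxy-6-methoxy-4-methylbenzaldehyde | COc1cc(C)c(Br)c(O)c1C=O | intermediate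
4 | 6-bromo-2-(hydroxymethyl)-3-methoxy-5-methylphenol | COc1cc(C)c(Br)c(O)c1CO | intermediate
5 | bis(trimethylsilyl) ether of 4 (phenol and benzylic alcohol both silylated) | COc1cc(C)c(Br)c(O[Si](C)(C)C)c1CO[Si](C)(C)C | intermediate (not isolated)
6 | lithium 3-methoxy-5-methyl-6-(trimethylsilyl)-2-[(trimethylsilyloxy)methyl]phenoxide | [Li+].COc1cc(C)c([Si](C)(C)C)c([O-])c1CO[Si](C)(C)C | intermediate (not isolated)
7 | 3-methoxy-5-methyl-6-(trimethylsilyl)-2-[(trimethylsilyloxy)methyl]phenyl trifluoromethanesulfonate | COc1cc(C)c([Si](C)(C)C)c(OS(=O)(=O)C(F)(F)F)c1CO[Si](C)(C)C | intermediate (not isolated)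
8 | 2-(hydroxymethyl)-3-methoxy-5-methyl-6-(trimethylsilyl)phenyl trifluoromethanesulfonate | COc1cc(C)c([Si](C)(C)C)c(OS(=O)(=O)C(F)(F)F)c1CO | intermediate
9 | 2,4-dihydroxy-6-methylbenzaldehyde | Cc1cc(O)cc(O)c1C=O | starting material
10 | 2,4-dihydroxy-6-methylphenyl formate | Cc1cc(O)cc(O)c1OC=O | intermediate (not isolated)
11 | 6-methylbenzene-1,2,4-triol | Cc1cc(O)cc(O)c1O | intermediate
12 | 3-methylbut-2-enoic acid | CC(C)=CC(=O)O | starting material
13 | 3-methyl-1-(2,4,5-trihydroxy-6-methylphenyl)but-2-en-1-one | CC(C)=CC(=O)c1c(C)c(O)c(O)cc1O | intermediate (not isolated)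
14 | 6,7-dihydroxy-2,2,5-trimethylchroman-4-one | Cc1c(O)c(O)cc2OC(C)(C)CC(=O)c12 | intermediate
15 | 2-{[(6-hydroxy-2,2,5-trimethyl-4-oxochroman-7-yl)oxy]methyl}-3-methoxy-5-methyl-6-(trimethylsilyl)phenyl trifluoromethanesulfonate | COc1cc(C)c([Si](C)(C)C)c(OS(=O)(=O)C(F)(F)F)c1COc1cc2OC(C)(C)CC(=O)c2c(C)c1O | intermediate
16 | potassium 6-phenoxide of 15 | [K+].COc1cc(C)c([Si](C)(C)C)c(OS(=O)(=O)C(F)(F)F)c1COc1cc2OC(C)(C)CC(=O)c2c(C)c1[O-] | intermediate (not isolated)
17 | aryne: ring A with a formal triple bond between A-1 and A-2, OMe on A-4, CH3 on A-6 and the A-3 CH2 group bound to O-7 of the potassium 6-phenoxide of ring B | [K+].COC1=C(COc2cc3OC(C)(C)CC(=O)c3c(C)c2[O-])C#CC(C)=C1 | intermediate (not isolated)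
18 | dibenzodioxepine acid: 11H-dibenzo[b,e][1,4]dioxepine built from rings A and B (CH2 bridge from A-3 to O-7, diaryl ether O-6–A-2), with CO2H on A-1, OMe on A-4, CH3 on A-6 and ring B still fused to the 2,2-dimethylpyran-4-one | COc1cc(C)c(C(=O)O)c2Oc3c(C)c4C(=O)CC(C)(C)Oc4cc3OCc12 | intermediate
19 | cyclic hemiacetal of 18 (OH on the bridging carbon, racemic, transient) | COc1cc(C)c(C(=O)O)c2Oc3c(C)c4C(=O)CC(C)(C)Oc4cc3OC(O)c12 | intermediate (not isolated)
20 | 3-formyl-2-[(7-hydroxy-2,2,5-trimethyl-4-oxochroman-6-yl)oxy]-4-methoxy-6-methylbenzoic acid | COc1cc(C)c(C(=O)O)c(Oc2c(C)c3C(=O)CC(C)(C)Oc3cc2O)c1C=O | intermediate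
21 | mixed anhydride of 20 with trifluoroacetic acid | COc1cc(C)c(C(=O)OC(=O)C(F)(F)F)c(Oc2c(C)c3C(=O)CC(C)(C)Oc3cc2O)c1C=O | intermediate (not isolated)
22 | O-methylmollicellin A (mollicellin A with OCH3 in place of the A-4 OH) | COc1cc(C)c2C(=O)Oc3cc4OC(C)(C)CC(=O)c4c(C)c3Oc2c1C=O | intermediate
23 | mollicellin A | Cc1cc(O)c(C=O)c2c1C(=O)Oc1cc3c(c(C)c1O2)C(=O)CC(C)(C)O3 | target

**Totals**

Total step count: 11.
Longest linear sequence: 9 steps (steps 1–4, then 7–11); steps 5–6 form the second branch.

**Steps most likely to fail**

Step 8 (proposed new method). The aryl anion on A-1 may be protonated before it meets CO2. Alternatively the phenoxide may be held as its carbonate under CO2, so that ring closure is outrun by intermolecular addition or by sulfonyl transfer from the triflate. The fallback uses known chemistry, sets out from 15 and returns at 18. Compound 15 is treated with CsF in MeCN at high dilution; the same aryne should cyclize onto the phenol and the aryl anion is simply protonated (intramolecular aryne O-arylation of a phenol), giving the carboxyl-free dibenzodioxepine F1. NBS in MeCN should brominate ring A para to the methoxy group, at A-1, to give the aryl bromide F2. Hydroxycarbonylation of F2 (CO, water, K2CO3, catalytic Pd(OAc)2 and Xantphos, dioxane, 90 °C) should then give acid 18.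

Step 9. Hydride abstraction from the ring methylene may be slow, because the carboxyl group lowers the electron density of ring A and the seven-membered ring holds the C–H bonds poorly aligned with the arene; DDQ could then attack elsewhere. The fallback sets out from 18 and returns at 22. BCl3 in CH2Cl2 at −78 °C should cleave the benzylic C–O bond heterolytically to the chloromethyl hydroxy acid F3, which is used at once. Trifluoroacetic anhydride closes the depsidone lactone to the chloromethyl depsidone F4. A Kornblum oxidation (AgBF4, DMSO, then Et3N) should turn CH2Cl into CHO and give 22.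

Step 2. The Lewis acid may cleave the methoxy group remote from bromine, or both methoxy groups, so that regiocontrol in the mono-demethylation is lost. The fallback sets out from 2 and returns at 8. BBr3 removes both methyl groups to give 3-bromo-2,6-dihydroxy-4-methylbenzaldehyde F5. NaBH4 gives 4-bromo-2-(hydroxymethyl)-5-methylbenzene-1,3-diol F6, which is silylated without purification because it loses water easily. The one-flask silylation, bromine–lithium exchange with retro-Brook shift, triflation and acidic work-up of step 4 should then give 3-hydroxy-2-(hydroxymethyl)-5-methyl-6-(trimethylsilyl)phenyl trifluoromethanesulfonate F7. Here the position of bromine, not the Lewis acid, decides which oxygen is triflated. MeI and K2CO3 in acetone should methylate the remaining phenol, and not the benzylic alcohol, to give 8.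

Further compounds

F1 | step 8 | dibenzodioxepine of 18 lacking the carboxyl group (H on A-1) | COc1cc(C)cc2Oc3c(C)c4C(=O)CC(C)(C)Oc4cc3OCc12
F2 | step 8 | dibenzodioxepine of 18 with Br in place of CO2H on A-1 | COc1cc(C)c(Br)c2Oc3c(C)c4C(=O)CC(C)(C)Oc4cc3OCc12
F3 | step 9 | 3-(chloromethyl)-2-[(7-hydroxy-2,2,5-trimethyl-4-oxochroman-6-yl)oxy]-4-methoxy-6-methylbenzoic acid | COc1cc(C)c(C(=O)O)c(Oc2c(C)c3C(=O)CC(C)(C)Oc3cc2O)c1CCl
F4 | step 9 | depsidone 22 with CH2Cl in place of CHO | COc1cc(C)c2C(=O)Oc3cc4OC(C)(C)CC(=O)c4c(C)c3Oc2c1CCl
F5 | step 2 | 3-bromo-2,6-dihydroxy-4-methylbenzaldehyde | Cc1cc(O)c(C=O)c(O)c1Br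
F6 | step 2 | 4-bromo-2-(hydroxymethyl)-5-methylbenzene-1,3-diol | Cc1cc(O)c(CO)c(O)c1Br
F7 | step 2 | 3-hydroxy-2-(hydroxymethyl)-5-methyl-6-(trimethylsilyl)phenyl trifluoromethanesulfonate | Cc1cc(O)c(CO)c(OS(=O)(=O)C(F)(F)F)c1[Si](C)(C)C
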